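The route rests on disconnecting the bond between C1 of one guaiacyl ring and the exocyclic carbinol carbon on C3 of the oxolane (O1, C2H2, C3, C4, C5). In one operation an aryl Grignard reagent adds to an all-trans 5-aryl-4-vinyloxolane-3-carbaldehyde: the C3 stereocentre, flanked by the bulky C4 branch and by C2H2–O1, steers Re-face attack (Felkin–Anh, seconded by an O1 chelate) and sets the carbinol centre. The aldehyde comes from one lipase-resolved benzylic centre (C5), relayed to C4 and C3 in a single cuprate addition/equilibration on a metathesis-made dihydrofuran ester; the vinyl group is a latent hydroxymethyl, and benzyl ethers mask both phenols.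

Key step: step 7

Step 1
Reactants: 1 4-(benzyloxy)-3-methoxybenzaldehyde; 2 vinylmagnesium bromide
Product: 3 rac-1-[4-(benzyloxy)-3-methoxyphenyl]prop-2-en-1-ol
Conditions: THF, 0 °C; aq. NH4Cl
Reagents that add atoms: none
Why: Grignard 1,2-addition of the vinyl nucleophile to the aromatic aldehyde should give the allylic benzylic alcohol; the new stereocentre forms racemic and is resolved in step 2.

Step 2
Reactants: 3 rac-1-[4-(benzyloxy)-3-methoxyphenyl]prop-2-en-1-ol
Product: 4 (1S)-1-[4-(benzyloxy)-3-methoxyphenyl]prop-2-en-1-ol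
Conditions: immobilised Candida antarctica lipase B, vinyl acetate, MTBE, 30 °C, run to about half conversion; chromatographic separation from the (R)-acetate
Reagents that add atoms: none
Why: Lipase-catalysed kinetic resolution by enantioselective transesterification (aryl as the large, vinyl as the medium substituent) should acylate the (R)-alcohol and leave the (S)-alcohol, which becomes C5 of the oxolane; at most half of 3 is carried on.

Step 3
Reactants: 4 (1S)-1-[4-(benzyloxy)-3-methoxyphenyl]prop-2-en-1-ol; 5 methyl 2-(bromomethyl)prop-2-enoate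
Product: 6 methyl 2-({[(1S)-1-[4-(benzyloxy)-3-methoxyphenyl]prop-2-en-1-yl]oxy}methyl)prop-2-enoate
Conditions: NaH, THF, 0 °C; then 5, 0 °C to rt
Reagents that add atoms: none
Why: Williamson-type O-allylation of the sodium alkoxide (SN2 or SN2′ on the 2-(bromomethyl)acrylate gives the same ether) should proceed without touching the carbinol configuration.

Step 4
Reactants: 6 methyl 2-({[(1S)-1-[4-(benzyloxy)-3-methoxyphenyl]prop-2-en-1-yl]oxy}methyl)prop-2-enoate
Product: 7 methyl (5S)-5-[4-(benzyloxy)-3-methoxyphenyl]-2,5-dihydrofuran-3-carboxylate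
Conditions: second-generation Grubbs catalyst RuCl2(=CHPh)(PCy3)(H2IMes) (5 mol%), CH2Cl2, 40 °C
Reagents that add atoms: none
Why: Ring-closing olefin metathesis of the 1,6-diene should close the 2,5-dihydrofuran with loss of ethene and place the ester on the new ring alkene, the stereocentre being a spectator.

Step 5
Reactants: 7 methyl (5S)-5-[4-(benzyloxy)-3-methoxyphenyl]-2,5-dihydrofuran-3-carboxylate; 2 vinylmagnesium bromide
Product: 9 methyl (3S,4S,5S)-5-[4-(benzyloxy)-3-methoxyphenyl]-4-ethenyloxolane-3-carboxylate, via silyl ketene acetal 8 (not isolated)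
Conditions: 2, CuBr·SMe2 (10 mol%), TMSCl, THF, −78 to −40 °C; then NaOMe (cat.), MeOH, 0 °C to rt
Reagents that add atoms: none
Why: Copper-catalysed, TMSCl-accelerated conjugate addition of the vinyl Grignard reagent to the cyclic enoate should occur on the ring face opposite the adjacent C5 aryl group (4,5-trans), and methanolysis of the silyl ketene acetal under NaOMe equilibration should put the C3 ester trans to the vinyl group (thermodynamic all-trans isomer), so C4 and C3 are both relayed from C5 in one operation.

Step 6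
Reactants: 9 methyl (3S,4S,5S)-5-[4-(benzyloxy)-3-methoxyphenyl]-4-ethenyloxolane-3-carboxylate
Product: 10 (3S,4S,5S)-5-[4-(benzyloxy)-3-methoxyphenyl]-4-ethenyloxolane-3-carbaldehyde
Conditions: i-Bu2AlH (1.1 equiv), CH2Cl2, −78 °C; aq. Rochelle salt
Reagents that add atoms: none
Why: Partial reduction of the methyl ester with DIBAL-H at −78 °C should stop at the aluminium hemiacetal and give the aldehyde on work-up; the all-trans arrangement is the thermodynamic one, so the epimerisable C3 centre is not endangered.

Step 7
Reactants: 10 (3S,4S,5S)-5-[4-(benzyloxy)-3-methoxyphenyl]-4-ethenyloxolane-3-carbaldehyde; 11 1-(benzyloxy)-4-bromo-2-methoxybenzene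
Product: 13 (S)-[4-(benzyloxy)-3-methoxyphenyl]{(3S,4S,5S)-5-[4-(benzyloxy)-3-methoxyphenyl]-4-ethenyloxolan-3-yl}methanol, via arylmagnesium bromide 12 (not isolated)
Conditions: 11, Mg, THF, 40 °C; then 10, THF/CH2Cl2, −78 to −20 °C; aq. NH4Cl
Reagents that add atoms: none
Why: The aryl Grignard reagent adds to the formyl group in a polar 1,2-addition through a magnesium-bound cyclic transition state; the closest known reaction type is the Felkin–Anh (Cram-chelate) controlled Grignard addition to an α-branched β-alkoxy aldehyde. No ring is closed. The new carbinol stereocentre is controlled by the neighbouring ring stereocentre C3: the C4 ring branch (it carries the vinyl group and is backed by the C5 aryl group on the formyl face) is the large group and stands anti to the incoming aryl, the ring C2H2 is the medium group next to the carbonyl oxygen, and the nucleophile passes the C3 hydrogen, which means attack on the Re face and the (S)-carbinol. A six-membered magnesium chelate between the formyl oxygen and ring oxygen O1 would expose the same Re face, so the open and the chelated model reinforce each other. The step needs facial selectivity at the aldehyde and retention of the epimerisable C3 centre; the first is secured by the size difference between the C4 branch and C2H2, the second by the low basicity of the aryl Grignard reagent at −78 °C and by the all-trans aldehyde already being the thermodynamic epimer. Chemoselectivity is no issue because the aldehyde is the only electrophile and both phenols are masked as benzyl ethers.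

Step 8
Reactants: 13 (S)-[4-(benzyloxy)-3-methoxyphenyl]{(3S,4S,5S)-5-[4-(benzyloxy)-3-methoxyphenyl]-4-ethenyloxolan-3-yl}methanol
Product: 15 (S)-[4-(benzyloxy)-3-methoxyphenyl]{(3S,4R,5S)-5-[4-(benzyloxy)-3-methoxyphenyl]-4-(hydroxymethyl)oxolan-3-yl}methanol, via aldehyde 14 (not isolated)
Conditions: O3, CH2Cl2/MeOH, −78 °C, stopped at consumption of the alkene; Me2S, −78 to 0 °C; then NaBH4, 0 °C
Reagents that add atoms: ozone, [O-][O+]=O
Why: Ozonolysis of the only C=C bond (a monosubstituted alkene, far more reactive toward ozone than the dialkoxyarenes) with reductive work-up and borohydride reduction of the aldehyde should turn the latent vinyl group into the hydroxymethyl group with the C4 configuration unchanged.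

Step 9
Reactants: 15 (S)-[4-(benzyloxy)-3-methoxyphenyl]{(3S,4R,5S)-5-[4-(benzyloxy)-3-methoxyphenyl]-4-(hydroxymethyl)oxolan-3-yl}methanol
Product: 16 (S)-(4-hydroxy-3-methoxyphenyl)[(3S,4R,5S)-5-(4-hydroxy-3-methoxyphenyl)-4-(hydroxymethyl)oxolan-3-yl]methanol
Conditions: H2 (1 atm), 10% Pd/C, EtOAc, rt, stopped at complete debenzylation
Reagents that add atoms: none
Why: Catalytic hydrogenolysis of the two aryl benzyl ethers under neutral conditions should be faster than cleavage of the benzylic alcohol or of the benzylic ring ether and frees both phenols without touching a stereocentre.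

Compound list
1 | 4-(benzyloxy)-3-methoxybenzaldehyde | COc1cc(C=O)ccc1OCc1ccccc1 | starting material
2 | vinylmagnesium bromide | C=C[Mg]Br | starting material
3 | rac-1-[4-(benzyloxy)-3-methoxyphenyl]prop-2-en-1-ol | COc1cc(C(O)C=C)ccc1OCc1ccccc1 | intermediate
4 | (1S)-1-[4-(benzyloxy)-3-methoxyphenyl]prop-2-en-1-ol | COc1cc([C@@H](O)C=C)ccc1OCc1ccccc1 | intermediate
5 | methyl 2-(bromomethyl)prop-2-enoate | COC(=O)C(=C)CBr | starting material
6 | methyl 2-({[(1S)-1-[4-(benzyloxy)-3-methoxyphenyl]prop-2-en-1-yl]oxy}methyl)prop-2-enoate | COC(=O)C(=C)CO[C@H](c1ccc(OCc2ccccc2)c(OC)c1)C=C | intermediate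
7 | methyl (5S)-5-[4-(benzyloxy)-3-methoxyphenyl]-2,5-dihydrofuran-3-carboxylate | COC(=O)C1=C[C@@H](c2ccc(OCc3ccccc3)c(OC)c2)OC1 | intermediate
8 | ({(4S,5S)-5-[4-(benzyloxy)-3-methoxyphenyl]-4-ethenyloxolan-3-ylidene}(methoxy)methoxy)trimethylsilane (ketene acetal geometry not defined) | COC(O[Si](C)(C)C)=C1CO[C@H](c2ccc(OCc3ccccc3)c(OC)c2)[C@H]1C=C | intermediate
9 | methyl (3S,4S,5S)-5-[4-(benzyloxy)-3-methoxyphenyl]-4-ethenyloxolane-3-carboxylate | COC(=O)[C@@H]1CO[C@H](c2ccc(OCc3ccccc3)c(OC)c2)[C@H]1C=C | intermediate
10 | (3S,4S,5S)-5-[4-(benzyloxy)-3-methoxyphenyl]-4-ethenyloxolane-3-carbaldehyde | O=C[C@@H]1CO[C@H](c2ccc(OCc3ccccc3)c(OC)c2)[C@H]1C=C | intermediate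
11 | 1-(benzyloxy)-4-bromo-2-methoxybenzene | COc1cc(Br)ccc1OCc1ccccc1 | starting material
12 | [4-(benzyloxy)-3-methoxyphenyl]magnesium bromide | COc1cc([Mg]Br)ccc1OCc1ccccc1 | intermediate
13 | (S)-[4-(benzyloxy)-3-methoxyphenyl]{(3S,4S,5S)-5-[4-(benzyloxy)-3-methoxyphenyl]-4-ethenyloxolan-3-yl}methanol | COc1cc([C@@H](O)[C@@H]2CO[C@H](c3ccc(OCc4ccccc4)c(OC)c3)[C@H]2C=C)ccc1OCc1ccccc1 | intermediate
14 | (2S,3S,4S)-2-[4-(benzyloxy)-3-methoxyphenyl]-4-{(S)-[4-(benzyloxy)-3-methoxyphenyl](hydroxy)methyl}oxolane-3-carbaldehyde | COc1cc([C@@H](O)[C@@H]2CO[C@H](c3ccc(OCc4ccccc4)c(OC)c3)[C@H]2C=O)ccc1OCc1ccccc1 | intermediate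
15 | (S)-[4-(benzyloxy)-3-methoxyphenyl]{(3S,4R,5S)-5-[4-(benzyloxy)-3-methoxyphenyl]-4-(hydroxymethyl)oxolan-3-yl}methanol | COc1cc([C@@H](O)[C@@H]2CO[C@H](c3ccc(OCc4ccccc4)c(OC)c3)[C@H]2CO)ccc1OCc1ccccc1 | intermediate
16 | (S)-(4-hydroxy-3-methoxyphenyl)[(3S,4R,5S)-5-(4-hydroxy-3-methoxyphenyl)-4-(hydroxymethyl)oxolan-3-yl]methanol | COc1cc([C@@H](O)[C@@H]2CO[C@H](c3ccc(O)c(OC)c3)[C@H]2CO)ccc1O | target

Total step count: 9. Longest linear sequence: 9 steps (1 to 16); bromide 11 enters directly in step 7.

Steps most likely to fail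

Step 7 (key step). The danger is insufficient facial discrimination at the formyl group, or enolisation of the aldehyde by the Grignard reagent with erosion of the C3 configuration. The fallback replaces substrate-controlled addition by acylation followed by reagent-controlled reduction. It sets out from ester 9, which is converted with MeNH(OMe)·HCl and i-PrMgCl (THF, −20 °C) into the N-methoxy-N-methyl amide F1. Acylation of arylmagnesium bromide 12 with F1 (THF, 0 °C) forms the same aryl–carbon bond and should give the aryl ketone F2. Because a simple hydride would follow the Felkin–Anh sense to the epimeric carbinol, F2 is reduced under catalyst control with 2-methyl-CBS-oxazaborolidine [1-methyl-3,3-diphenyltetrahydro-1H,3H-pyrrolo[1,2-c][1,3,2]oxazaborole] of the appropriate hand and BH3·SMe2 (THF, −20 °C). This should deliver the (S)-carbinol, and the sequence comes back to the route at 13.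

Step 5. The danger is a slow 1,4-addition with competing 1,2-attack of the vinyl Grignard reagent on the ester, deprotonation at the benzylic C5–H, or cleavage of the allylic C5–O bond. The fallback sets out from 7 and uses a soft stabilised carbanion. Michael addition of nitromethane (DBU, MeCN, rt, the base also equilibrating C3) should give the all-trans nitromethyl ester F3. A Nef reaction (NaOMe, MeOH; then aq. TiCl3/NH4OAc) should give the formyl ester F4. Wittig methylenation (Ph3P=CH2 from Ph3PCH3Br and KOt-Bu, THF, 0 °C) comes back to the route at 9.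

Step 6. The danger is over-reduction, by collapse of the aluminium hemiacetal before the quench and further reduction of the released aldehyde. The fallback is a two-step redox detour from 9: full reduction with LiAlH4 (THF, 0 °C) to the primary alcohol F5, then oxidation with Dess–Martin periodinane (NaHCO3, CH2Cl2, 0 °C to rt), which comes back to the route at 10.

Further compounds
F1 | step 7 | (3S,4S,5S)-5-[4-(benzyloxy)-3-methoxyphenyl]-4-ethenyl-N-methoxy-N-methyloxolane-3-carboxamide | CON(C)C(=O)[C@@H]1CO[C@H](c2ccc(OCc3ccccc3)c(OC)c2)[C@H]1C=C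
F2 | step 7 | [4-(benzyloxy)-3-methoxyphenyl]{(3S,4S,5S)-5-[4-(benzyloxy)-3-methoxyphenyl]-4-ethenyloxolan-3-yl}methanone | COc1cc(C(=O)[C@@H]2CO[C@H](c3ccc(OCc4ccccc4)c(OC)c3)[C@H]2C=C)ccc1OCc1ccccc1
F3 | step 5 | methyl (3S,4R,5S)-5-[4-(benzyloxy)-3-methoxyphenyl]-4-(nitromethyl)oxolane-3-carboxylate | COC(=O)[C@@H]1CO[C@H](c2ccc(OCc3ccccc3)c(OC)c2)[C@H]1C[N+](=O)[O-]
F4 | step 5 | methyl (3S,4S,5S)-5-[4-(benzyloxy)-3-methoxyphenyl]-4-formyloxolane-3-carboxylate | COC(=O)[C@@H]1CO[C@H](c2ccc(OCc3ccccc3)c(OC)c2)[C@H]1C=O
F5 | step 6 | {(3R,4S,5S)-5-[4-(benzyloxy)-3-methoxyphenyl]-4-ethenyloxolan-3-yl}methanol | OC[C@@H]1CO[C@H](c2ccc(OCc3ccccc3)c(OC)c2)[C@H]1C=C
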